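The carbocycle (C4a, C5, C6, C7, C8, C8a; isochromene numbering) is read as an opened 7‑oxanorbornene. The tertiary C7–OH and C4a are the two ends of a former furan oxygen bridge, and the cis C8–OH/C8a–C1H2O pair is a former Z‑alkene. One exo Diels–Alder reaction between a tetronate‑derived 2‑silyloxy‑4‑methoxy‑5‑methylfuran and a menthone‑ketal 1,3‑dioxin‑4‑one forms C4a–C8a and C7–C8 and sets C7, C8 and C8a at once. Reduction and bridge opening give a 3‑methoxy‑enone that takes up the enyne side chain by 1,2‑addition and allylic transposition; hydroalkoxylation of the alkyne then closes the pyran ring.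

Key step: step 6

Remark on the chemistry: atom labels C1–C8a are the isochromene positions of the target. Compounds 6–8 are used as racemates, because their only stereocentre becomes the planar C5 of furan 9. The new carbinol centre of 29 is left uncontrolled, because it is erased within step 17.

Step 1
Reactants: 1 5-(methoxymethylidene)-2,2-dimethyl-1,3-dioxane-4,6-dione
Product: 2 5-(hydroxymethylidene)-2,2-dimethyl-1,3-dioxane-4,6-dione (formyl Meldrum's acid)
Conditions: 2 M HCl (aq), 20 °C
Reagents that add atoms: water, O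
Why: Acid hydrolysis by addition–elimination at the doubly activated enol-ether carbon should exchange methoxy for hydroxy and give the hydrogen-bonded enol.

Step 2
Reactants: 2 formyl Meldrum's acid; 3 (−)-menthone
Product: 5 (6R,7S,10R)-10-methyl-7-(propan-2-yl)-1,5-dioxaspiro[5.5]undec-2-en-4-one, via formylketene 4 (not isolated)
Conditions: 3 (3 equiv), PhMe, 110 °C; chromatography
Reagents that add atoms: none
Why: Thermal retro-[4+2] fragmentation of 2 (loss of acetone and CO2) should give formylketene, which the ketone carbonyl traps in an oxa-[4+2] cycloaddition; the spiro centre is not controlled, so the two spiro epimers are separated and the (6R) epimer is carried on.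

Step 3
Reactants: 6 ethyl 2-(acetyloxy)propanoate (racemate)
Product: 7 4-hydroxy-5-methylfuran-2(5H)-one (5-methyltetronic acid)
Conditions: LiN(SiMe3)2 (2.2 equiv), THF, −78 → 20 °C; then HCl (aq)
Reagents that add atoms: none
Why: Dieckmann condensation of the acetate enolate onto the ethyl ester should close the tetronic acid, driven by deprotonation of the vinylogous acid.

Step 4
Reactants: 7 5-methyltetronic acid
Product: 8 4-methoxy-5-methylfuran-2(5H)-one
Conditions: Me2SO4, K2CO3, acetone, 56 °C
Reagents that add atoms: dimethyl sulfate, COS(=O)(=O)OC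
Why: Williamson-type O-alkylation of the vinylogous carboxylate at the 4-oxygen should give the methyl tetronate.

Step 5
Reactants: 8 4-methoxy-5-methylfuran-2(5H)-one
Product: 9 tert-butyl[(4-methoxy-5-methylfuran-2-yl)oxy]dimethylsilane
Conditions: TBSOTf, Et3N, CH2Cl2, 0 °C
Reagents that add atoms: tert-butyldimethylsilyl trifluoromethanesulfonate, CC(C)(C)[Si](C)(C)OS(=O)(=O)C(F)(F)F
Why: Soft enolisation (O-silylation of the lactone carbonyl, then γ-deprotonation) should give the aromatic 2-silyloxyfuran, in which the former stereocentre is planar.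

Step 6
Reactants: 5 menthone-ketal dioxinone; 9 2-silyloxy-4-methoxy-5-methylfuran
Product: 10 exo Diels–Alder adduct: 1-(tert-butyldimethylsilyloxy)-3-methoxy-4-methyl-7-oxabicyclo[2.2.1]hept-2-ene whose C5–C6 bond is cis-fused on the exo face to the 1,3-dioxan-4-one ring of the menthone ketal (C5 carries the ketal oxygen and is bonded to the methyl bridgehead; C6 carries the lactone carbonyl and is bonded to the silyloxy bridgehead)
Conditions: 9 (1.5 equiv), PhMe, 80 °C, sealed tube
Reagents that add atoms: none
Why: A thermal normal-electron-demand [4+2] cycloaddition is expected, in which the furan HOMO, raised by the 2-silyloxy and 4-methoxy donors and largest at the methyl-bearing C5, pairs with the β-carbon of the dioxinone alkene (LUMO lowered by the lactone carbonyl), so that C7–C8 and C4a–C8a form in the required regiochemical sense; the closest known reaction types are the Diels–Alder reactions of 2-silyloxyfurans with acrylates and of furan with vinylene carbonate. The carbocycle C4a–C5–C6–C7–C8–C8a is closed by an intermolecular suprafacial cycloaddition, first as the boat of a 7-oxabicyclo[2.2.1]heptene in which the furan oxygen still bridges C7 and C4a. C8 and C8a are set cis to each other by the ring-locked Z-alkene of 5, and C7 is set relative to them by the exo topology (dioxanone ring on the side of the oxygen bridge), which should be favoured because the endo mode would place the spiro-menthane ketal under the furan ring and because furan cycloadditions are reversible. The absolute sense is set by the menthone ketal, whose isopropyl-bearing carbon shields one face of the dioxinone so that the furan adds to the face flanked by the ring CH2. The step needs regio-, exo- and π-facial selectivity; the first is secured by the matched donor/acceptor polarisation, the other two by the spiro ketal.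

Step 7
Reactants: 10 exo adduct
Product: 12 (4R,5R,6S)-4,5-dihydroxy-6-(hydroxymethyl)-3-methoxy-4-methylcyclohex-2-en-1-one, via bridged diol 11 (not isolated)
Conditions: LiAlH4, THF, −20 °C; then Bu4NF, AcOH, THF, 0 °C
Reagents that add atoms: none
Why: Hydride should reduce the ketal-lactone to the primary alcohol while the hemiketal alkoxide expels menthone and frees the secondary hydroxyl, and fluoride then removes the bridgehead silyl group so that the hemiketal alkoxide opens the oxygen bridge to the vinylogous ester with the bridge oxygen left as the tertiary hydroxyl; no stereocentre is touched, and reducing before opening avoids a β-keto-lactone that could epimerise at C8a.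

Step 8
Reactants: 12 triol
Product: 13 (4R,5R,6S)-3-methoxy-4-methyl-4,5-bis[(triethylsilyl)oxy]-6-{[(triethylsilyl)oxy]methyl}cyclohex-2-en-1-one
Conditions: Et3SiOTf (3.5 equiv), 2,6-lutidine, CH2Cl2, −78 → 0 °C
Reagents that add atoms: triethylsilyl trifluoromethanesulfonate, CC[Si](CC)(CC)OS(=O)(=O)C(F)(F)F
Why: The silyl triflate should silylate primary, secondary and tertiary hydroxyls alike, which blocks retro-aldol and β-elimination pathways and the later competition of the secondary hydroxyl in ring closure.

Step 9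
Reactants: 13 tris(triethylsilyl) ether
Product: 14 (4R,5R,6S)-2-chloro-3-methoxy-4-methyl-4,5-bis[(triethylsilyl)oxy]-6-{[(triethylsilyl)oxy]methyl}cyclohex-2-en-1-one
Conditions: NCS, CH2Cl2, 0 → 20 °C
Reagents that add atoms: N-chlorosuccinimide, O=C1CCC(=O)N1Cl
Why: Electrophilic chlorination should occur at C2, the only nucleophilic carbon of the vinylogous ester, which places chlorine on the future C5 before any other alkene is present.

Step 10
Reactants: 15 methacrolein; 16 (Z)-but-2-ene
Product: 18 (3R,4S)-2,4-dimethylhexa-1,5-dien-3-ol, via B-crotyldiisopinocampheylborane 17 (not isolated)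
Conditions: 16, n-BuLi, KOtBu, THF, −78 → −45 °C; (+)-Ipc2BOMe, BF3·OEt2, −78 °C; 15, −78 °C; NaOH, H2O2
Reagents that add atoms: none
Why: Brown crotylboration through a chair Zimmerman–Traxler transition state should give the syn product from the Z-crotyl group, and the isopinocampheyl groups derived from (−)-α-pinene direct addition to the Re face of the aldehyde, which sets (3R,4S).

Step 11
Reactants: 18 dienol
Product: 19 (3S,4R)-3,5-dimethylhex-5-ene-1,4-diol
Conditions: Sia2BH (from BH3·SMe2, 2-methylbut-2-ene), THF, 0 °C; NaOH, H2O2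
Reagents that add atoms: hydrogen peroxide, OO
Why: The hindered dialkylborane should hydroborate the monosubstituted vinyl group anti-Markovnikov much faster than the 1,1-disubstituted allylic isopropenyl group, and oxidation with retention gives the primary alcohol without touching the stereocentres.

Step 12
Reactants: 19 diol
Product: 21 (2R,3S)-3-methyl-2-(prop-1-en-2-yl)oxolane, via primary tosylate 20 (not isolated)
Conditions: TsCl, Et3N, DMAP (cat.), CH2Cl2, 0 °C; then KOtBu, THF, 0 → 20 °C
Reagents that add atoms: none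
Why: Selective sulfonylation of the primary hydroxyl followed by 5-exo-tet Williamson closure by the secondary alkoxide should form the oxolane with retention at the carbinol carbon, so the syn diol gives the cis-2,3-disubstituted ring.

Step 13
Reactants: 21 isopropenyl oxolane
Product: 22 1-[(2R,3S)-3-methyloxolan-2-yl]ethan-1-one
Conditions: O3, CH2Cl2, −78 °C; Me2S
Reagents that add atoms: ozone, [O-][O+]=O
Why: Ozonolysis of the 1,1-disubstituted alkene with neutral reductive work-up should give the methyl ketone without epimerising the α-stereocentre.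

Step 14
Reactants: 22 methyl ketone; 23 1,4-bis(trimethylsilyl)buta-1,3-diyne
Product: 25 (2R)-2-[(2R,3S)-3-methyloxolan-2-yl]-6-(trimethylsilyl)hexa-3,5-diyn-2-ol, via lithium silylbutadiynide 24 (not isolated)
Conditions: 23, MeLi·LiBr, Et2O, 20 °C; MgBr2·OEt2; 22, Et2O–CH2Cl2, −78 °C
Reagents that add atoms: none
Why: Monodesilylation gives the acetylide, and after transmetallation to magnesium a Cram-chelate addition (magnesium bridging the ketone and ring oxygens) should deliver the nucleophile to the carbonyl face anti to ring carbon C3 and its cis methyl, which sets the (R)-carbinol.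

Step 15
Reactants: 25 diynyl carbinol
Product: 26 (2R,3E)-2-[(2R,3S)-3-methyloxolan-2-yl]-6-(trimethylsilyl)hex-3-en-5-yn-2-ol
Conditions: NaAlH2(OCH2CH2OMe)2, THF, 0 → 20 °C
Reagents that add atoms: none
Why: Alkoxide-directed trans-hydroalumination should reduce only the propargylic triple bond, and protonolysis gives the E-alkene with the distal silylalkyne untouched.

Step 16
Reactants: 26 silyl enyne
Product: 27 (2R,3E)-2-[(2R,3S)-3-methyloxolan-2-yl]hex-3-en-5-yn-2-ol
Conditions: K2CO3, MeOH, 20 °C
Reagents that add atoms: none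
Why: Methoxide-mediated protodesilylation should free the terminal alkyne.

Step 17
Reactants: 14 chloro vinylogous ester; 27 enyne
Product: 30 (4S,5R,6R)-2-chloro-4-(hydroxymethyl)-3-[(3E,5R)-5-hydroxy-5-[(2R,3S)-3-methyloxolan-2-yl]hex-3-en-1-yn-1-yl]-6-methyl-5,6-bis[(triethylsilyl)oxy]cyclohex-2-en-1-one, via dilithiated enyne 28 (not isolated), via tertiary carbinol adduct 29 (not isolated)
Conditions: 27 (1.5 equiv), n-BuLi (3.0 equiv), THF, −78 °C; 14, −78 → 0 °C; then 1 M HCl, THF, 0 °C
Reagents that add atoms: water, O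
Why: In a Stork–Danheiser sequence the weakly basic lithium acetylide should add 1,2 to the vinylogous ester carbonyl, and mild acid then ionises the tertiary carbinol with methoxy assistance and hydrolyses the oxocarbenium ion to the transposed enone, while the primary triethylsilyl ether is cleaved in the same acid and the ring stereocentres are untouched.

Step 18
Reactants: 30 alkynyl enone
Product: 31 (7R,8R,8aS)-5-chloro-3-[(1E,3R)-3-hydroxy-3-[(2R,3S)-3-methyloxolan-2-yl]but-1-en-1-yl]-7-methyl-7,8-bis[(triethylsilyl)oxy]-1,7,8,8a-tetrahydro-6H-isochromen-6-one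
Conditions: Ph3PAuCl, AgOTf (5 mol% each), CH2Cl2, 0 °C
Reagents that add atoms: none
Why: Activation of the alkyne by cationic monovalent gold should lead to 6-endo-dig attack of the primary hydroxyl at the distal alkyne carbon, which is the δ-position of the ynenone and carries the cation-stabilising alkenyl group, and protodeauration gives the pyran ring, as in the cycloisomerisation of 2-alkynylbenzyl alcohols and aldehydes to isochromenes.

Step 19
Reactants: 31 bis(triethylsilyl) ether
Product: 32 target
Conditions: Bu4NF, AcOH (1:1), THF, 0 → 20 °C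
Reagents that add atoms: none
Why: Buffered fluoride should cleave both silyl ethers without the base-induced retro-aldol or the acid-induced ionisation of the tertiary allylic alcohol that the product could suffer.

Compound list
1 | 5-(methoxymethylidene)-2,2-dimethyl-1,3-dioxane-4,6-dione | COC=C1C(=O)OC(C)(C)OC1=O | starting material
2 | 5-(hydroxymethylidene)-2,2-dimethyl-1,3-dioxane-4,6-dione (formyl Meldrum's acid) | OC=C1C(=O)OC(C)(C)OC1=O | intermediate
3 | (−)-menthone, (2S,5R)-5-methyl-2-(propan-2-yl)cyclohexan-1-one | CC(C)[C@@H]1CC[C@@H](C)CC1=O | starting material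
4 | formylketene (3-oxoprop-1-en-1-one) | O=CC=C=O | intermediate (not isolated)
5 | (6R,7S,10R)-10-methyl-7-(propan-2-yl)-1,5-dioxaspiro[5.5]undec-2-en-4-one | CC(C)[C@@H]1CC[C@@H](C)C[C@]12OC=CC(=O)O2 | intermediate
6 | ethyl 2-(acetyloxy)propanoate (racemate) | CCOC(=O)C(C)OC(C)=O | starting material
7 | 4-hydroxy-5-methylfuran-2(5H)-one (racemate) | CC1OC(=O)C=C1O | intermediate
8 | 4-methoxy-5-methylfuran-2(5H)-one (racemate) | COC1=CC(=O)OC1C | intermediate
9 | tert-butyl[(4-methoxy-5-methylfuran-2-yl)oxy]dimethylsilane | COc1cc(O[Si](C)(C)C(C)(C)C)oc1C | intermediate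
10 | exo Diels–Alder adduct of 9 and 5 (silyloxy-bridgehead 7-oxanorbornene cis-fused on its exo face to the menthone-ketal dioxanone; C7, C8 and C8a as in the target) | C[C@@]12C(OC)=C[C@@](O[Si](C)(C)C(C)(C)C)(O1)[C@H]1C(=O)O[C@@]3(C[C@H](C)CC[C@H]3C(C)C)O[C@@H]21 | intermediate
11 | 1-(tert-butyldimethylsilyloxy)-6-exo-(hydroxymethyl)-3-methoxy-4-methyl-7-oxabicyclo[2.2.1]hept-2-en-5-exo-ol | C[C@@]12C(OC)=C[C@@](O[Si](C)(C)C(C)(C)C)(O1)[C@@H](CO)[C@H]2O | intermediate (not isolated)
12 | (4R,5R,6S)-4,5-dihydroxy-6-(hydroxymethyl)-3-methoxy-4-methylcyclohex-2-en-1-one | COC1=CC(=O)[C@@H](CO)[C@@H](O)[C@@]1(C)O | intermediate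
13 | (4R,5R,6S)-3-methoxy-4-methyl-4,5-bis[(triethylsilyl)oxy]-6-{[(triethylsilyl)oxy]methyl}cyclohex-2-en-1-one | COC1=CC(=O)[C@@H](CO[Si](CC)(CC)CC)[C@@H](O[Si](CC)(CC)CC)[C@@]1(C)O[Si](CC)(CC)CC | intermediate
14 | (4R,5R,6S)-2-chloro-3-methoxy-4-methyl-4,5-bis[(triethylsilyl)oxy]-6-{[(triethylsilyl)oxy]methyl}cyclohex-2-en-1-one | COC1=C(Cl)C(=O)[C@@H](CO[Si](CC)(CC)CC)[C@@H](O[Si](CC)(CC)CC)[C@@]1(C)O[Si](CC)(CC)CC | intermediate
15 | methacrolein (2-methylprop-2-enal) | CC(=C)C=O | starting material
16 | (Z)-but-2-ene | C/C=C\C | starting material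
17 | (Z)-but-2-en-1-yl-bis(isopinocampheyl)borane, isopinocampheyl groups from (−)-α-pinene | C/C=C\CB([C@H]1C[C@H]2C[C@@H]([C@@H]1C)C2(C)C)[C@H]1C[C@H]2C[C@@H]([C@@H]1C)C2(C)C | intermediate (not isolated)
18 | (3R,4S)-2,4-dimethylhexa-1,5-dien-3-ol | C[C@@H](C=C)[C@@H](O)C(C)=C | intermediate
19 | (3S,4R)-3,5-dimethylhex-5-ene-1,4-diol | C[C@@H](CCO)[C@@H](O)C(C)=C | intermediate
20 | (3S,4R)-4-hydroxy-3,5-dimethylhex-5-en-1-yl 4-methylbenzenesulfonate | C[C@@H](CCOS(=O)(=O)c1ccc(C)cc1)[C@@H](O)C(C)=C | intermediate (not isolated)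
21 | (2R,3S)-3-methyl-2-(prop-1-en-2-yl)oxolane | C[C@H]1CCO[C@H]1C(C)=C | intermediate
22 | 1-[(2R,3S)-3-methyloxolan-2-yl]ethan-1-one | C[C@H]1CCO[C@H]1C(C)=O | intermediate
23 | 1,4-bis(trimethylsilyl)buta-1,3-diyne | C[Si](C)(C)C#CC#C[Si](C)(C)C | starting material
24 | lithium 4-(trimethylsilyl)buta-1,3-diyn-1-ide | [Li]C#CC#C[Si](C)(C)C | intermediate (not isolated)
25 | (2R)-2-[(2R,3S)-3-methyloxolan-2-yl]-6-(trimethylsilyl)hexa-3,5-diyn-2-ol | C[C@H]1CCO[C@H]1[C@](C)(O)C#CC#C[Si](C)(C)C | intermediate
26 | (2R,3E)-2-[(2R,3S)-3-methyloxolan-2-yl]-6-(trimethylsilyl)hex-3-en-5-yn-2-ol | C[C@H]1CCO[C@H]1[C@](C)(O)/C=C/C#C[Si](C)(C)C | intermediate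
27 | (2R,3E)-2-[(2R,3S)-3-methyloxolan-2-yl]hex-3-en-5-yn-2-ol | C[C@H]1CCO[C@H]1[C@](C)(O)/C=C/C#C | intermediate
28 | O,C-dilithio derivative of 27 (lithium alkoxide and lithium acetylide) | [Li]C#C/C=C/[C@@](C)(O[Li])[C@@H]1OCC[C@@H]1C | intermediate (not isolated)
29 | 1,2-adduct of 28 and 14: 2-chloro-1-[(3E,5R)-5-hydroxy-5-[(2R,3S)-3-methyloxolan-2-yl]hex-3-en-1-yn-1-yl]-3-methoxy-4-methyl-4,5-bis[(triethylsilyl)oxy]-6-{[(triethylsilyl)oxy]methyl}cyclohex-2-en-1-ol, ring centres (4R,5R,6S), either configuration at C1 | COC1=C(Cl)C(O)(C#C/C=C/[C@@](C)(O)[C@@H]2OCC[C@@H]2C)[C@@H](CO[Si](CC)(CC)CC)[C@@H](O[Si](CC)(CC)CC)[C@@]1(C)O[Si](CC)(CC)CC | intermediate (not isolated)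
30 | (4S,5R,6R)-2-chloro-4-(hydroxymethyl)-3-[(3E,5R)-5-hydroxy-5-[(2R,3S)-3-methyloxolan-2-yl]hex-3-en-1-yn-1-yl]-6-methyl-5,6-bis[(triethylsilyl)oxy]cyclohex-2-en-1-one | O=C1C(Cl)=C(C#C/C=C/[C@@](C)(O)[C@@H]2OCC[C@@H]2C)[C@@H](CO)[C@@H](O[Si](CC)(CC)CC)[C@@]1(C)O[Si](CC)(CC)CC | intermediate
31 | (7R,8R,8aS)-5-chloro-3-[(1E,3R)-3-hydroxy-3-[(2R,3S)-3-methyloxolan-2-yl]but-1-en-1-yl]-7-methyl-7,8-bis[(triethylsilyl)oxy]-1,7,8,8a-tetrahydro-6H-isochromen-6-one | C[C@H]1CCO[C@H]1[C@](C)(O)/C=C/C1=CC2=C(Cl)C(=O)[C@](C)(O[Si](CC)(CC)CC)[C@H](O[Si](CC)(CC)CC)[C@@H]2CO1 | intermediate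
32 | (7R,8R,8aS)-5-chloro-7,8-dihydroxy-3-[(1E,3R)-3-hydroxy-3-[(2R,3S)-3-methyloxolan-2-yl]but-1-en-1-yl]-7-methyl-1,7,8,8a-tetrahydro-6H-isochromen-6-one | C[C@H]1CCO[C@H]1[C@](C)(O)/C=C/C1=CC2=C(Cl)C(=O)[C@](C)(O)[C@H](O)[C@@H]2CO1 | target

Total step count: 19. Longest linear sequence: 10 steps (steps 3–9 and 17–19; the side-chain branch, steps 10–19, is equally long).

Steps most likely to fail

Step 6. The push–pull alkene of 5 may be too weak a dienophile, so that the cycloaddition stalls or reverts. The reaction may also divert to open-chain conjugate addition, exo and facial selectivity may erode, or the bridgehead silyl ketal may collapse early and expose a β-keto-lactone that epimerises at C8a. The fallback sets out from 5 and 9 and comes back at 10, and replaces the pericyclic step by a two-stage ionic annulation. A catalytic silyl triflate (Me3SiOTf, CH2Cl2, −78 °C) would activate the lactone carbonyl of 5 for a vinylogous Mukaiyama–Michael addition of 9 through its methyl-bearing carbon. This would give the butenolide silyl ketene acetal F1. On warming with the same Lewis acid, the ketene acetal carbon would add to the butenolide carbonyl held beside it, with silyl transfer to the new bridgehead oxygen, and this gives 10. The tether allows only the cis closure.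

Step 17. Addition of the acetylide to the hindered vinylogous ester may be slow against deprotonation at the α′-carbon followed by loss of the β-silyloxy group. The acid needed for the transposition may also ionise the tertiary allylic alcohol of the side chain or strip the secondary silyl ether. The fallback sets out from 14 and 22 and comes back at 30, and separates the two tasks. Lithium (trimethylsilyl)acetylide (trimethylsilylacetylene, n-BuLi, THF, −78 → 0 °C) followed by 1 M HCl would give the silylethynyl enone F2, and K2CO3 in MeOH would give the terminal alkyne F3. In parallel, 22 would take up ethynylmagnesium bromide under the same chelate control to give the ethynyl carbinol F4. Hydrozirconation with Cp2Zr(H)Cl and iodinolysis would give the (E)-vinyl iodide F5. Sonogashira coupling of F3 with F5 (Pd(PPh3)4, CuI, i-Pr2NH, 20 °C) would give 30; the vinyl iodide should react well ahead of the ring vinyl chloride.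

Step 18. The ring closure may lose regiocontrol (5-exo attack at the proximal alkyne carbon), the Lewis-acidic metal may ionise the tertiary allylic alcohol, or the catalyst may be deactivated by the free hydroxyls. The fallback sets out from 30 and comes back at 31, and uses electrophile-induced cyclisation and then dehalogenation. Iodine with NaHCO3 in MeCN at 0 °C would give, by 6-endo-dig iodoetherification, the 4-iodo-isochromenone F6. Its vinyl iodide would then be reduced selectively with Bu3SnH and Pd(PPh3)4 in THF to give 31, the vinyl chloride being left in place.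

Further compounds
F1 | step 6 | vinylogous Michael adduct of 9 and 5 in its silyl ketene acetal form: 4-methoxy-5-methylfuran-2(5H)-one carrying at C5 the 4-(tert-butyldimethylsilyloxy)-2H-1,3-dioxin-2-yl ring of the menthone ketal, C7 and C8 as in 10 | COC1=CC(=O)O[C@]1(C)[C@@H]1O[C@]2(C[C@H](C)CC[C@H]2C(C)C)OC(O[Si](C)(C)C(C)(C)C)=C1
F2 | step 17 | (4S,5R,6R)-2-chloro-4-(hydroxymethyl)-6-methyl-5,6-bis[(triethylsilyl)oxy]-3-[(trimethylsilyl)ethynyl]cyclohex-2-en-1-one | O=C1C(Cl)=C(C#C[Si](C)(C)C)[C@@H](CO)[C@@H](O[Si](CC)(CC)CC)[C@@]1(C)O[Si](CC)(CC)CC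
F3 | step 17 | (4S,5R,6R)-2-chloro-3-ethynyl-4-(hydroxymethyl)-6-methyl-5,6-bis[(triethylsilyl)oxy]cyclohex-2-en-1-one | O=C1C(Cl)=C(C#C)[C@@H](CO)[C@@H](O[Si](CC)(CC)CC)[C@@]1(C)O[Si](CC)(CC)CC
F4 | step 17 | (2R)-2-[(2R,3S)-3-methyloxolan-2-yl]but-3-yn-2-ol | C[C@H]1CCO[C@H]1[C@](C)(O)C#C
F5 | step 17 | (2R,3E)-4-iodo-2-[(2R,3S)-3-methyloxolan-2-yl]but-3-en-2-ol | C[C@H]1CCO[C@H]1[C@](C)(O)/C=C/I
F6 | step 18 | (7R,8R,8aS)-5-chloro-3-[(1E,3R)-3-hydroxy-3-[(2R,3S)-3-methyloxolan-2-yl]but-1-en-1-yl]-4-iodo-7-methyl-7,8-bis[(triethylsilyl)oxy]-1,7,8,8a-tetrahydro-6H-isochromen-6-one | C[C@H]1CCO[C@H]1[C@](C)(O)/C=C/C1=C(I)C2=C(Cl)C(=O)[C@](C)(O[Si](CC)(CC)CC)[C@H](O[Si](CC)(CC)CC)[C@@H]2CO1
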